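**Retrosynthetic overview**
1. The target is 5,7-dihydroxy-2-icosylchromone. The C5 and C7 phenols are carried as methyl ethers and released last with BBr3.
2. Key disconnection: the C2–CH2 bond and the O1–C2 bond of the γ-pyrone ring (ring C) are cut together. This leads back to B-icosyl-9-BBN (from 1-icosene) and the open-chain ketone 3,3-dichloro-1-(2-hydroxy-4,6-dimethoxyphenyl)prop-2-en-1-one.
3. Enabling feature: C2 carries the ring oxygen O1 and is the β-carbon of the C2=C3–C4=O enone. It is therefore a vinylogous carboxyl carbon and can be carried as a CCl2 group. The phenol oxygen on C8a is placed to close a six-membered ring on it and takes one chloride, and palladium exchanges the other chloride for the chain.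
4. The dichlorovinyl ketone comes from 1,3,5-trimethoxybenzene and 3,3-dichloroacryloyl chloride by Friedel–Crafts acylation, then chelation-directed loss of one ortho methyl.
5. Ring order: benzene ring A is bought. The γ-pyrone ring C is the only ring formed, and it is formed in the key step.

Key step: step 4

Remark on the chemistry: the side chain is read as an unbranched chain of twenty carbons (icosyl). The target has no stereocentre, so no step has to control configuration. 9-BBN is drawn as its monomer.

**Route**

Step 1
Reactants: 1 3,3-dichloroacrylic acid
Product: 2 3,3-dichloroacryloyl chloride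
Conditions: (COCl)2 (1.2 equiv), DMF (cat.), CH2Cl2, 0 °C → rt; distil
Reagents that add atoms: oxalyl chloride, ClC(=O)C(=O)Cl
Why: Acid chloride formation through the chloroiminium species made from catalytic DMF should proceed cleanly, because the electron-poor dichloroalkene is inert to the reagent.

Step 2
Reactants: 2 3,3-dichloroacryloyl chloride; 3 1,3,5-trimethoxybenzene
Product: 4 3,3-dichloro-1-(2,4,6-trimethoxyphenyl)prop-2-en-1-one
Conditions: AlCl3 (1.1 equiv), CH2Cl2, −20 → 0 °C; ice/1 M HCl
Reagents that add atoms: none
Why: In this Friedel–Crafts acylation the acylium ion from 2 attacks a threefold activated arene whose three free positions are equivalent, and the resulting ketone is deactivated toward a second acylation.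

Step 3
Reactants: 4 3,3-dichloro-1-(2,4,6-trimethoxyphenyl)prop-2-en-1-one
Product: 5 3,3-dichloro-1-(2-hydroxy-4,6-dimethoxyphenyl)prop-2-en-1-one
Conditions: BCl3 (1.2 equiv, 1 M in CH2Cl2), CH2Cl2, −78 → 0 °C; cold 1 M HCl
Reagents that add atoms: none
Why: In this chelation-directed aryl methyl ether cleavage BCl3 bridges the ketone oxygen and one flanking methoxy oxygen, so only one of the two equivalent ortho methyl groups should be lost, and the acidic quench keeps the hydrogen-bonded phenol from closing early.

Step 4
Reactants: 5 3,3-dichloro-1-(2-hydroxy-4,6-dimethoxyphenyl)prop-2-en-1-one; 6 1-icosene; 7 9-borabicyclo[3.3.1]nonane (9-BBN)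
Product: 10 5,7-dimethoxy-2-icosyl-4H-chromen-4-one, via B-icosyl-9-BBN 8 (not isolated), via 2-chloro-5,7-dimethoxychromone 9 (not isolated)
Conditions: 6 (1.4 equiv), 7 (1.3 equiv, 0.5 M in THF), 0 °C → rt; separately 5, K3PO4·H2O (4 equiv), THF, 40 °C, 30 min; combine, Pd(OAc)2 (3 mol %), SPhos (6 mol %), 60 °C
Reagents that add atoms: none
Why: Proposed new method: 9-BBN adds to 1-icosene with anti-Markovnikov regiochemistry to give the primary borane 8, while K3PO4 deprotonates the chelated phenol of 5, whose oxygen attacks the dichlorinated β-carbon (the future C2) and expels one chloride by addition–elimination, closing the O1–C2 bond of the γ-pyrone ring in a 6-endo-trig mode to give 9. Zerovalent palladium then inserts into the remaining C2–Cl bond, which is activated as a vinylogous acyl chloride, the hydroxyborate of 8 transfers its primary alkyl group, and reductive elimination forms the C2–CH2 bond (B-alkyl Suzuki–Miyaura coupling). The closest known reaction types are the base cyclization of o-hydroxyaryl β,β-dichlorovinyl ketones to 2-chlorochromones followed by Suzuki–Miyaura arylation at C2, and the domino carbon–heteroatom closure/Suzuki–Miyaura coupling of o-(gem-dihalovinyl)phenols and -anilines, which accepts B-alkyl-9-BBN partners; what is new is merging ring closure and sp2–sp3 coupling on a dichlorovinyl ketone. No stereocentre is formed. The step needs single rather than double alkylation and 6-endo rather than 5-exo closure: the ortho phenoxide consumes one chloride intramolecularly before the coupling (pre-stirring with base) or directly after it, both orders converging on 10, and only the β-carbon of the enone is electrophilic, so the oxygen attacks there. SPhos should make reductive elimination faster than β-hydride elimination, and the slight excess of alkene over 9-BBN leaves no B–H bond that could reduce the C4 ketone.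

Step 5
Reactants: 10 5,7-dimethoxy-2-icosyl-4H-chromen-4-one
Product: 11 5,7-dihydroxy-2-icosyl-4H-chromen-4-one (target)
Conditions: BBr3 (5 equiv), CH2Cl2, −78 °C → rt; ice water
Reagents that add atoms: none
Why: In this Lewis acid cleavage of aryl methyl ethers with BBr3 the C5 methyl should leave first with help from chelation to the C4 carbonyl and the C7 methyl with the excess reagent at room temperature, while the γ-pyrone ring and the saturated chain are inert.

**Compound list**
1 | 3,3-dichloroacrylic acid | OC(=O)C=C(Cl)Cl | starting material
2 | 3,3-dichloroacryloyl chloride | ClC(=O)C=C(Cl)Cl | intermediate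
3 | 1,3,5-trimethoxybenzene | COc1cc(OC)cc(OC)c1 | starting material
4 | 3,3-dichloro-1-(2,4,6-trimethoxyphenyl)prop-2-en-1-one | COc1cc(OC)c(C(=O)C=C(Cl)Cl)c(OC)c1 | intermediate
5 | 3,3-dichloro-1-(2-hydroxy-4,6-dimethoxyphenyl)prop-2-en-1-one | COc1cc(O)c(C(=O)C=C(Cl)Cl)c(OC)c1 | intermediate
6 | 1-icosene | CCCCCCCCCCCCCCCCCCC=C | starting material
7 | 9-borabicyclo[3.3.1]nonane (9-BBN, monomer) | C1CC2CCCC(C1)B2 | starting material
8 | B-icosyl-9-borabicyclo[3.3.1]nonane | CCCCCCCCCCCCCCCCCCCCB1C2CCCC1CCC2 | intermediate
9 | 2-chloro-5,7-dimethoxy-4H-chromen-4-one | COc1cc(OC)c2c(c1)oc(Cl)cc2=O | intermediate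
10 | 5,7-dimethoxy-2-icosyl-4H-chromen-4-one | CCCCCCCCCCCCCCCCCCCCc1cc(=O)c2c(OC)cc(OC)cc2o1 | intermediate
11 | 5,7-dihydroxy-2-icosyl-4H-chromen-4-one | CCCCCCCCCCCCCCCCCCCCc1cc(=O)c2c(O)cc(O)cc2o1 | target

Total step count: 5
Longest linear sequence: 5 steps (1 → 2 → 4 → 5 → 10 → 11)

**Steps most likely to fail**

Step 4 (Proposed new method).
- What may go wrong:
  - The wet base may hydrolyse the C2–Cl bond of the ring-closed intermediate before oxidative addition.
  - β-Hydride elimination from the alkylpalladium species may cause net hydrodechlorination.
  - Coupling may occur at both chlorides if ring closure lags behind.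
- Fallback, from 5 back to 10, in two separate polar events without palladium or boron:
  - Compound 5 is closed on its own with K2CO3 in acetone, and 2-chloro-5,7-dimethoxychromone 9 is isolated.
  - 1-Bromoicosane (purchased) is converted with Mg in THF into icosylmagnesium bromide F1.
  - With CuBr·SMe2 (10 mol %) in THF at −40 °C, the Grignard reagent replaces the C2 chloride of 9 by conjugate addition–elimination. This is the textbook substitution of β-halo enones by organocopper reagents, and it should give 10.

Step 2.
- What may go wrong:
  - A second arene molecule may attack the dichlorinated β-carbon of the Lewis acid-activated enone.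
  - Methyl groups may be lost without control, with early ring closure.
- Fallback, from 2 back to 5, bypassing 4 and step 3:
  - Compound 2 acylates purchased 3,5-dimethoxyphenol on oxygen (Et3N, CH2Cl2, 0 °C) to give 3,5-dimethoxyphenyl 3,3-dichloroprop-2-enoate F2.
  - A Fries rearrangement with TiCl4 in 1,2-dichloroethane moves the acyl group to the chelation-favoured ortho position and should deliver 5 directly.

Step 5.
- What may go wrong:
  - The cleavage may stall after loss of the chelated C5 methyl, so that the C7 ether survives.
  - The boron chelates of the long-chain substrate may precipitate.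
- Fallback, from 10 back to 11, removing each methyl by the mechanism that suits it:
  - BCl3 in CH2Cl2 at 0 °C takes only the chelated C5 methyl and gives 5-hydroxy-2-icosyl-7-methoxy-4H-chromen-4-one F3.
  - Sodium ethanethiolate (NaSEt) in DMF at 120 °C then removes the C7 methyl by SN2 attack on carbon. Acidic work-up should give 11.

**Further compounds**
F1 | step 4 | icosylmagnesium bromide | CCCCCCCCCCCCCCCCCCCC[Mg]Br
F2 | step 2 | 3,5-dimethoxyphenyl 3,3-dichloroprop-2-enoate | COc1cc(OC)cc(OC(=O)C=C(Cl)Cl)c1
F3 | step 5 | 5-hydroxy-2-icosyl-7-methoxy-4H-chromen-4-one | CCCCCCCCCCCCCCCCCCCCc1cc(=O)c2c(O)cc(OC)cc2o1
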